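I began from a one-step world, where each product comes straight from the starting material and the share of target (the selectivity) stays flat in time. Delta did not behave so: its share fell from 95.8% at 4.00 h to 79.7% at 20.0 h. So I asked what delta must hold at its stop.

| flask | starting material | protic impurity | remark | time |
|---|---|---|---|---|
| delta | 2.4 M | 0.48 M | the very flask that is asked about, followed so far |  |
| epsilon | 2.4 M | 0.72 M | run made earlier |  |
| flask | 2.4 M | 0.480 M |  | 3.0 d |

| run | time / h | target / % | isomer of the product / % | starting material / % |
|---|---|---|---|---|
| delta | 1.50 | 2.1 | 0.2 | 59.3 |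
| delta | 2.50 | 3.5 | 0.1 | 47.8 |
| delta | 4.00 | 4.6 | 0.2 | 36.3 |
| delta | 6.00 | 5.6 | 0.7 | 28.6 |
| delta | 10.0 | 7.2 | 1.4 | 20.2 |
| delta | 15.0 | 9.2 | 2.1 | 14.5 |
| delta | 20.0 | 10.2 | 2.6 | 9.6 |
| epsilon | 2.50 | 2.8 | 0 | 42.6 |
| epsilon | 8.00 | 6.0 | 0.7 | 20.0 |
| epsilon | 15.0 | 8.1 | 1.9 | 12.4 |
| epsilon | 20.0 | 9.0 | 2.4 | 7.9 |
| epsilon | 30.0 | 10.6 | 3.5 | 4.5 |
| epsilon | 40.0 | 10.5 | 4.2 | 2.4 |
| epsilon | 48.0 | 10.9 | 4.4 | 1.1 |

(readings scatter by 0.3 percentage points)

- a species is counted by the starting material in it: one self-condensation product counts as two
- on the list of suspects stand: starting material <-> other conformer; starting material -> target; other conformer -> isomer of the product; other conformer <-> third conformer; third conformer -> third product; 2 other conformer -> self-condensation product; starting material <-> dormant form; starting material + protic impurity -> quenched substrate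

- share of target in target plus isomer of the product at 1.0 h
- share of target in target plus isomer of the product at 8.0 h
- share of target in target plus isomer of the product at 3.0 d

I took target first. Between 10.0 h and 20.0 h, delta lost 11 percentage points of starting material and gained 3 points of target. That reads as 0.283 of target per starting material lost. Applied to the 9.6% remaining at 20.0 h, it put delta's target at 12.9% by 3.0 d.

Isomer of the product came next. At 20.0 h, delta's reading stood above epsilon's, by a factor of 1.08. Scaling epsilon's last reading by it gave delta 4.77% at 48.0 h. A straight line from epsilon's last stretch added 1.3 points by 3.0 d.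

That line was the weak link. Epsilon's pace had fallen to about half between its stretches, so I counted 0.5 of the gain. Delta's isomer became 5.42%.

That made 0.419 the end ratio, isomer of the product per target at delta's stop. It gave a share of 70.5%.

The forecast said 98%, 86% and 70%, with “Isomer should plateau near 5.3”. My share stood slightly higher.

The flask gave 97.5%, 88.2% and 69.3%, each inside the forecast's range.

    starting material ⇌ other conformer (K = 9.10, k = 0.00178 min⁻¹)
    starting material → target (k = 3.20 × 10⁻⁴ min⁻¹)
    other conformer → isomer of the product (k = 2.03 × 10⁻⁴ min⁻¹)
    other conformer ⇌ third conformer (K = 1.30, k = 0.0207 min⁻¹)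
    third conformer → third product (k = 8.41 × 10⁻⁴ min⁻¹)
    2 other conformer → self-condensation product (k = 0.00243 M⁻¹ min⁻¹)
    starting material ⇌ dormant form (K = 0.470, k = 0.00239 min⁻¹)
    starting material + protic impurity → quenched substrate (k = 0.00666 M⁻¹ min⁻¹)

At 3.00 d, the flask still held 1.85% of other conformer and 2.36% of third conformer. Put on its 12.9% of target, the end ratio of 0.419 gives 5.41% of isomer of the product, and the flask held 5.73%. The neighbour flask with 0.29 M of protic impurity held 14.2% of target at 3.00 d. There the end ratio gives 5.95% of isomer of the product, and that flask held 6.12%.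

(The numbers in the tables stem from a simulated flask on assumed constants, noise included.)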